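Ring A (C1–C5, C10) is disconnected at the C3–C4 bond, next to its most congested atom, the gem-dimethyl carbon C4 lodged between C3 and the chain-bearing C5. C4 is therefore generated last, as a tertiary radical: iron-hydride hydrogen-atom transfer to an isopropenyl group on C5 triggers a 6-endo Giese closure onto the C10 vinyl ketone, giving the quaternary carbon and the ring in one operation. The precursor is an acyclic β-keto ester with C5 and C10 already set by iridium-catalysed allylic alkylation, carrying the isopropenyl donor, the acryloyl acceptor and a ketal-masked 3-oxobutyl chain; its ester is benzyl, not methyl, so that hydrogenolysis later frees the C9 carboxyl.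

Key step: step 10

Remarks on the chemistry:
- C-labels (C1–C5, C9, C10) are labdane-type labels of the target: ring A = C1, C2, C3, C4 (gem-dimethyl), C5 (CH with the 3-oxobutyl chain), C10 (quaternary, CH3 and the C9 ketone). Locants inside compound names are systematic.
- Assumption: the sense of induction of the iridium–phosphoramidite catalyst in step 5 is assigned by analogy. The ligand antipode is the one that gives 3R in 8, and the lithium-chelated enolate is expected to give 2S with it.
- Assumption: (2E)-4-bromo-3-methylbut-2-en-1-yl acetate 21 is taken as a purchasable C5 building block.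

Step 1
Reactants: 1 methacrolein; 2 triethyl phosphonoacetate
Product: 3 ethyl (2E)-4-methylpenta-2,4-dienoate
Conditions: NaH, THF, 0 °C → rt
Reagents that add atoms: none
Why: Horner–Wadsworth–Emmons olefination of an enal with a stabilised phosphonate anion is reliably E-selective and leaves the 1,1-disubstituted alkene alone.

Step 2
Reactants: 3 ethyl (2E)-4-methylpenta-2,4-dienoate
Product: 4 (2E)-4-methylpenta-2,4-dien-1-ol
Conditions: i-Bu2AlH (2.2 equiv), CH2Cl2, −78 → 0 °C; aq. potassium sodium tartrate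
Reagents that add atoms: none
Why: Hydride reduction of a conjugated ester by i-Bu2AlH is 1,2-selective and should give the dienyl alcohol without touching the diene.

Step 3
Reactants: 4 (2E)-4-methylpenta-2,4-dien-1-ol
Product: 5 methyl (2E)-4-methylpenta-2,4-dien-1-yl carbonate
Conditions: ClCO2Me, pyridine, CH2Cl2, 0 °C
Reagents that add atoms: methyl chloroformate, COC(=O)Cl
Why: O-acylation of a primary allylic alcohol with a chloroformate installs the carbonate leaving group needed for ionisation by iridium.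

Step 4
Reactants: 6 methyl 2-methyl-3-oxobutanoate (racemic)
Product: 7 benzyl 2-methyl-3-oxobutanoate (racemic)
Conditions: BnOH, DMAP (cat.), toluene, reflux (−MeOH)
Reagents that add atoms: benzyl alcohol, OCc1ccccc1
Why: DMAP-catalysed transesterification of an enolisable β-keto ester proceeds through the acylketene and is driven by distilling out methanol.

Step 5
Reactants: 5 methyl (2E)-4-methylpenta-2,4-dien-1-yl carbonate; 7 benzyl 2-methyl-3-oxobutanoate
Product: 8 benzyl (2S,3R)-2-acetyl-2-methyl-3-(prop-1-en-2-yl)pent-4-enoate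
Conditions: [Ir(cod)Cl]2 (2 mol%), BINOL-derived N-(2-methyltetrahydroquinolinyl) phosphoramidite (single antipode, 4 mol%), TBD (10 mol%), THF, 25 °C; then 5, 7, LiOt-Bu (1 equiv), 25 °C
Reagents that add atoms: none
Why: Iridium-catalysed branched-selective asymmetric allylic alkylation, in which the ligand fixes the face of the allyl terminus attacked (C3, catalyst control) and the lithium-chelated Z-enolate presents one face in the ligand pocket (C2), so both adjacent centres should form in one bond construction.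

Step 6
Reactants: 8 benzyl (2S,3R)-2-acetyl-2-methyl-3-(prop-1-en-2-yl)pent-4-enoate; 9 methyl vinyl ketone
Product: 10 benzyl (2S,3R,4E)-2-acetyl-2-methyl-6-oxo-3-(prop-1-en-2-yl)hept-4-enoate
Conditions: second-generation Hoveyda–Grubbs catalyst (5 mol%), 9 (3 equiv), CH2Cl2, 40 °C
Reagents that add atoms: none
Why: Olefin cross-metathesis couples the monosubstituted vinyl group with the electron-poor enone partner E-selectively, while the hindered 1,1-disubstituted isopropenyl group should not enter the catalytic cycle.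

Step 7
Reactants: 10 benzyl (2S,3R,4E)-2-acetyl-2-methyl-6-oxo-3-(prop-1-en-2-yl)hept-4-enoate
Product: 11 benzyl (2S,3R)-2-acetyl-2-methyl-6-oxo-3-(prop-1-en-2-yl)heptanoate
Conditions: [(Ph3P)CuH]6 (5 mol%), PhSiH3 (1.5 equiv), t-BuOH (2 equiv), toluene, 0 °C → rt
Reagents that add atoms: none
Why: Copper hydride conjugate reduction delivers hydride only to the enone β-carbon, and t-BuOH protonates the copper enolate before it can add to the acetyl group; the isolated alkene and the saturated ketone are inert.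

Step 8
Reactants: 11 benzyl (2S,3R)-2-acetyl-2-methyl-6-oxo-3-(prop-1-en-2-yl)heptanoate
Product: 12 benzyl (2S,3R)-2-acetyl-2-methyl-5-(2-methyl-1,3-dioxolan-2-yl)-3-(prop-1-en-2-yl)pentanoate
Conditions: HOCH2CH2OH, PPTS (cat.), benzene, reflux (Dean–Stark)
Reagents that add atoms: ethylene glycol, OCCO
Why: Acid-catalysed dioxolane formation should be chemoselective because the unhindered side-chain methyl ketone reacts far faster than the acetyl group shielded by the quaternary C2.

Step 9
Reactants: 12 benzyl (2S,3R)-2-acetyl-2-methyl-5-(2-methyl-1,3-dioxolan-2-yl)-3-(prop-1-en-2-yl)pentanoate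
Product: 15 benzyl (2S,3R)-2-acryloyl-2-methyl-5-(2-methyl-1,3-dioxolan-2-yl)-3-(prop-1-en-2-yl)pentanoate, via Mannich base 13 (not isolated), via methiodide 14 (not isolated)
Conditions: LiN(SiMe3)2, THF, −78 °C; CH2=NMe2+ I−, −78 °C → rt; MeI, CH2Cl2, rt; aq. NaHCO3, CH2Cl2, rt
Reagents that add atoms: dimethyl(methylene)ammonium iodide, C=[N+](C)C.[I-]
Why: Mannich methylenation, in which the kinetic enolate of the only enolisable ketone is aminomethylated and N-methylation followed by mild-base E1cB elimination releases the vinyl ketone.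

Step 10
Reactants: 15 benzyl (2S,3R)-2-acryloyl-2-methyl-5-(2-methyl-1,3-dioxolan-2-yl)-3-(prop-1-en-2-yl)pentanoate
Product: 16 benzyl (1S,2R)-1,3,3-trimethyl-2-[2-(2-methyl-1,3-dioxolan-2-yl)ethyl]-6-oxocyclohexane-1-carboxylate
Conditions: Fe(acac)3 (30 mol%), PhSiH3 (2.5 equiv), EtOH/HOCH2CH2OH (5:1), 60 °C, 0.02 M
Reagents that add atoms: none
Why: Fe(acac)3 is turned by PhSiH3 in ethanol into an iron hydride that hands a hydrogen atom to the terminal CH2 of the C5 isopropenyl group in the Markovnikov sense, so C4 becomes a tertiary radical bearing two methyl groups; this nucleophilic radical adds to C3, the unsubstituted β-carbon of the acryloyl group, and the α-keto radical is reduced to an enolate that ethanol protonates. The closest known reaction type is the metal-hydride hydrogen-atom-transfer reductive coupling of an unactivated alkene with an enone, run here intramolecularly as a Giese cyclisation. Ring A closes in the 6-endo-trig mode, favoured over 5-exo attack at C2 because the radical is polarity-matched with the enone terminus and the carbonyl lies inside the forming ring. No stereocentre is created (C4 carries two methyls, C2 becomes CH2), and C5 and C10 cannot epimerise under these neutral conditions. The step needs hydrogen-atom transfer to the 1,1-disubstituted alkene instead of the enone, secured by the higher reactivity of the electron-rich alkene toward the metal hydride, and ring closure before the radical is reduced, secured by donor and acceptor sitting on adjacent carbons and by dilution.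

Step 11
Reactants: 16 benzyl (1S,2R)-1,3,3-trimethyl-2-[2-(2-methyl-1,3-dioxolan-2-yl)ethyl]-6-oxocyclohexane-1-carboxylate
Product: 17 benzyl (1S,6R)-1,5,5-trimethyl-6-[2-(2-methyl-1,3-dioxolan-2-yl)ethyl]-2-{[(trifluoromethyl)sulfonyl]oxy}cyclohex-2-ene-1-carboxylate
Conditions: KN(SiMe3)2, THF, −78 °C; PhNTf2, −78 → 0 °C
Reagents that add atoms: N-phenylbis(trifluoromethanesulfonimide), O=S(=O)(N(c1ccccc1)S(=O)(=O)C(F)(F)F)C(F)(F)F
Why: Enol triflate formation is regiodefined because the temporary C1 ketone can enolise only toward C2 (C10 is quaternary), and the potassium enolate is O-sulfonylated by the triflimide.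

Step 12
Reactants: 17 benzyl (1S,6R)-1,5,5-trimethyl-6-[2-(2-methyl-1,3-dioxolan-2-yl)ethyl]-2-{[(trifluoromethyl)sulfonyl]oxy}cyclohex-2-ene-1-carboxylate
Product: 18 benzyl (1R,6R)-1,5,5-trimethyl-6-[2-(2-methyl-1,3-dioxolan-2-yl)ethyl]cyclohex-2-ene-1-carboxylate
Conditions: Pd(OAc)2 (5 mol%), PPh3 (10 mol%), HCO2H, n-Bu3N, DMF, 60 °C
Reagents that add atoms: none
Why: Palladium-catalysed formate reduction of an enol triflate (oxidative addition, decarboxylation of formate to a palladium hydride, reductive elimination) replaces C–O by C–H and leaves the benzyl ester and ketal intact; the descriptor at C1 changes only through ligand priorities.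

Step 13
Reactants: 18 benzyl (1R,6R)-1,5,5-trimethyl-6-[2-(2-methyl-1,3-dioxolan-2-yl)ethyl]cyclohex-2-ene-1-carboxylate
Product: 19 (1R,2R)-1,3,3-trimethyl-2-[2-(2-methyl-1,3-dioxolan-2-yl)ethyl]cyclohexane-1-carboxylic acid
Conditions: H2 (1 atm), 10% Pd/C, EtOAc, rt
Reagents that add atoms: none
Why: Heterogeneous hydrogenation saturates the disubstituted ring alkene and hydrogenolyses the benzyl ester in the same operation, completing removal of the C1 oxygen without touching either stereocentre.

Step 14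
Reactants: 19 (1R,2R)-1,3,3-trimethyl-2-[2-(2-methyl-1,3-dioxolan-2-yl)ethyl]cyclohexane-1-carboxylic acid
Product: 20 1-{(1R,2R)-1,3,3-trimethyl-2-[2-(2-methyl-1,3-dioxolan-2-yl)ethyl]cyclohexyl}ethan-1-one
Conditions: MeLi (4 equiv), Et2O, 0 °C → rt; poured into ice-water
Reagents that add atoms: methyllithium, [Li]C
Why: Addition of an organolithium to a lithium carboxylate stops at the ketone stage because the tetrahedral adduct does not collapse until the quench, and it works well for hindered tertiary acids.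

Step 15
Reactants: 20 1-{(1R,2R)-1,3,3-trimethyl-2-[2-(2-methyl-1,3-dioxolan-2-yl)ethyl]cyclohexyl}ethan-1-one; 21 (2E)-4-bromo-3-methylbut-2-en-1-yl acetate
Product: 22 (2E)-3-methyl-6-oxo-6-{(1R,2R)-1,3,3-trimethyl-2-[2-(2-methyl-1,3-dioxolan-2-yl)ethyl]cyclohexyl}hex-2-en-1-yl acetate
Conditions: LiN(i-Pr)2 (1.05 equiv), THF, −78 °C; 21 (1.5 equiv), DMPU, −78 → −30 °C
Reagents that add atoms: none
Why: Kinetic enolate alkylation, in which the methyl group is the only enolisable position and SN2 displacement of the primary allylic bromide at low temperature should outrun attack on the acetate, the alkene geometry being carried over unchanged.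

Step 16
Reactants: 22 (2E)-3-methyl-6-oxo-6-{(1R,2R)-1,3,3-trimethyl-2-[2-(2-methyl-1,3-dioxolan-2-yl)ethyl]cyclohexyl}hex-2-en-1-yl acetate
Product: 23 (2E)-3-methyl-6-oxo-6-[(1R,2R)-1,3,3-trimethyl-2-(3-oxobutyl)cyclohexyl]hex-2-en-1-yl acetate (CNP0326957.1)
Conditions: PPTS (cat.), acetone/H2O, 50 °C
Reagents that add atoms: water, O
Why: Mild acid-catalysed ketal hydrolysis frees the side-chain ketone under conditions that should spare the allylic acetate, and neither stereocentre is α to a carbonyl hydrogen that could epimerise.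

Compound list
1 | methacrolein (2-methylprop-2-enal) | CC(=C)C=O | starting material
2 | triethyl phosphonoacetate | CCOC(=O)CP(=O)(OCC)OCC | starting material
3 | ethyl (2E)-4-methylpenta-2,4-dienoate | CCOC(=O)/C=C/C(C)=C | intermediate
4 | (2E)-4-methylpenta-2,4-dien-1-ol | OC/C=C/C(C)=C | intermediate
5 | methyl (2E)-4-methylpenta-2,4-dien-1-yl carbonate | COC(=O)OC/C=C/C(C)=C | intermediate
6 | methyl 2-methyl-3-oxobutanoate (racemic) | COC(=O)C(C)C(C)=O | starting material
7 | benzyl 2-methyl-3-oxobutanoate (racemic) | CC(=O)C(C)C(=O)OCc1ccccc1 | intermediate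
8 | benzyl (2S,3R)-2-acetyl-2-methyl-3-(prop-1-en-2-yl)pent-4-enoate | C=C[C@H](C(C)=C)[C@@](C)(C(C)=O)C(=O)OCc1ccccc1 | intermediate
9 | methyl vinyl ketone (but-3-en-2-one) | CC(=O)C=C | starting material
10 | benzyl (2S,3R,4E)-2-acetyl-2-methyl-6-oxo-3-(prop-1-en-2-yl)hept-4-enoate | CC(=O)/C=C/[C@H](C(C)=C)[C@@](C)(C(C)=O)C(=O)OCc1ccccc1 | intermediate
11 | benzyl (2S,3R)-2-acetyl-2-methyl-6-oxo-3-(prop-1-en-2-yl)heptanoate | CC(=O)CC[C@H](C(C)=C)[C@@](C)(C(C)=O)C(=O)OCc1ccccc1 | intermediate
12 | benzyl (2S,3R)-2-acetyl-2-methyl-5-(2-methyl-1,3-dioxolan-2-yl)-3-(prop-1-en-2-yl)pentanoate | CC1(OCCO1)CC[C@H](C(C)=C)[C@@](C)(C(C)=O)C(=O)OCc2ccccc2 | intermediate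
13 | benzyl (2S,3R)-2-[3-(dimethylamino)propanoyl]-2-methyl-5-(2-methyl-1,3-dioxolan-2-yl)-3-(prop-1-en-2-yl)pentanoate (Mannich base) | CC1(OCCO1)CC[C@H](C(C)=C)[C@@](C)(C(=O)CCN(C)C)C(=O)OCc2ccccc2 | intermediate
14 | N-methyl quaternary ammonium iodide of 13 (methiodide) | CC1(OCCO1)CC[C@H](C(C)=C)[C@@](C)(C(=O)CC[N+](C)(C)C)C(=O)OCc2ccccc2.[I-] | intermediate
15 | benzyl (2S,3R)-2-acryloyl-2-methyl-5-(2-methyl-1,3-dioxolan-2-yl)-3-(prop-1-en-2-yl)pentanoate | CC1(OCCO1)CC[C@H](C(C)=C)[C@@](C)(C(=O)C=C)C(=O)OCc2ccccc2 | intermediate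
16 | benzyl (1S,2R)-1,3,3-trimethyl-2-[2-(2-methyl-1,3-dioxolan-2-yl)ethyl]-6-oxocyclohexane-1-carboxylate | CC1(OCCO1)CC[C@@H]2C(C)(C)CCC(=O)[C@@]2(C)C(=O)OCc3ccccc3 | intermediate
17 | benzyl (1S,6R)-1,5,5-trimethyl-6-[2-(2-methyl-1,3-dioxolan-2-yl)ethyl]-2-{[(trifluoromethyl)sulfonyl]oxy}cyclohex-2-ene-1-carboxylate | CC1(OCCO1)CC[C@@H]2C(C)(C)CC=C(OS(=O)(=O)C(F)(F)F)[C@@]2(C)C(=O)OCc3ccccc3 | intermediate
18 | benzyl (1R,6R)-1,5,5-trimethyl-6-[2-(2-methyl-1,3-dioxolan-2-yl)ethyl]cyclohex-2-ene-1-carboxylate | CC1(OCCO1)CC[C@@H]2C(C)(C)CC=C[C@@]2(C)C(=O)OCc3ccccc3 | intermediate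
19 | (1R,2R)-1,3,3-trimethyl-2-[2-(2-methyl-1,3-dioxolan-2-yl)ethyl]cyclohexane-1-carboxylic acid | CC1(OCCO1)CC[C@@H]2C(C)(C)CCC[C@@]2(C)C(=O)O | intermediate
20 | 1-{(1R,2R)-1,3,3-trimethyl-2-[2-(2-methyl-1,3-dioxolan-2-yl)ethyl]cyclohexyl}ethan-1-one | CC1(OCCO1)CC[C@@H]2C(C)(C)CCC[C@@]2(C)C(C)=O | intermediate
21 | (2E)-4-bromo-3-methylbut-2-en-1-yl acetate | BrC/C(C)=C/COC(C)=O | starting material
22 | (2E)-3-methyl-6-oxo-6-{(1R,2R)-1,3,3-trimethyl-2-[2-(2-methyl-1,3-dioxolan-2-yl)ethyl]cyclohexyl}hex-2-en-1-yl acetate | CC1(OCCO1)CC[C@@H]2C(C)(C)CCC[C@@]2(C)C(=O)CC/C(C)=C/COC(C)=O | intermediate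
23 | (2E)-3-methyl-6-oxo-6-[(1R,2R)-1,3,3-trimethyl-2-(3-oxobutyl)cyclohexyl]hex-2-en-1-yl acetate | CC(=O)CC[C@@H]1C(C)(C)CCC[C@@]1(C)C(=O)CC/C(C)=C/COC(C)=O | target

Total step count: 16. Longest linear sequence: 15 steps (steps 1–3 and 5–16, from methacrolein).

Steps most likely to fail

Step 5. The enolate faces may be poorly discriminated when the ketone substituent is only a methyl group, eroding control at C2 of 8, and the dienyl electrophile may give some linear product. The fallback sets out from 1 and 6 and returns at 10, and fixes both centres through a chair-like sigmatropic transition state. Wittig olefination of 1 with 1-(triphenylphosphoranylidene)propan-2-one (toluene, 80 °C) should give (3E)-5-methylhexa-3,5-dien-2-one F1. Corey–Bakshi–Shibata reduction ((S)-methyl oxazaborolidine, BH3·SMe2, THF, −30 °C) should give (2R,3E)-5-methylhexa-3,5-dien-2-ol F2. DMAP-catalysed transesterification with 6 (toluene, reflux) gives (2R,3E)-5-methylhexa-3,5-dien-2-yl 2-methyl-3-oxobutanoate F3. Dianionic Carroll rearrangement (LiN(i-Pr)2, 2.2 equiv, THF, −78 °C → reflux) then proceeds through a chair with the carbinol methyl equatorial and the C-methyl of the chelated dianion cis to the allylic oxygen. This transfers the carbinol chirality and should give (2S,3R,4E)-2-acetyl-2-methyl-3-(prop-1-en-2-yl)hex-4-enoic acid F4, which is esterified at once (BnBr, K2CO3, DMF, 0 °C) to benzyl (2S,3R,4E)-2-acetyl-2-methyl-3-(prop-1-en-2-yl)hex-4-enoate F5. Cross-metathesis of F5 with 9 under the conditions of step 6 (propene lost in place of ethylene) gives 10.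

Step 10. The metal hydride may reduce the vinyl ketone, the tertiary radical may be quenched before it cyclises, or the acryloyl group may oligomerise. The fallback sets out from 12 and returns at 16, and separates radical generation from the enone by using a tertiary halide and tin hydride. Cobalt-catalysed Markovnikov hydrochlorination of the isopropenyl group of 12 (Co(BF4)2·6H2O with a salicylaldimine ligand, TsCl, PhSiH3, EtOH, rt) should give benzyl (2S,3S)-2-acetyl-3-(2-chloropropan-2-yl)-2-methyl-5-(2-methyl-1,3-dioxolan-2-yl)pentanoate F6. The Mannich sequence of step 9 then passes through the chloro Mannich base F7 and its methiodide F8 to benzyl (2S,3S)-2-acryloyl-3-(2-chloropropan-2-yl)-2-methyl-5-(2-methyl-1,3-dioxolan-2-yl)pentanoate F9. Slow addition of Bu3SnH/AIBN in toluene at 100 °C generates the same C4 radical by chlorine abstraction and should close ring A by the same 6-endo Giese addition to give 16.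

Step 15. Acyl transfer from the acetate of 21 to the lithium enolate, or proton exchange between product and enolate leading to double alkylation. The fallback sets out from 19 and returns at 22, and replaces the hard enolate by a soft, doubly stabilised carbanion. Activation of 19 with 1,1'-carbonyldiimidazole (THF, rt) gives the acyl imidazole F10. Addition of LiCH2SO2Ph (from methyl phenyl sulfone and n-BuLi, THF, −78 → 0 °C) gives the β-keto sulfone F11. Alkylation with 21 (K2CO3, DMF, rt) gives the alkylated β-keto sulfone F12 as a mixture at the sulfonyl carbon. Reductive desulfonylation with aluminium amalgam (THF/H2O, rt) gives 22.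

Further compounds
F1 | step 5 | (3E)-5-methylhexa-3,5-dien-2-one | CC(=O)/C=C/C(C)=C
F2 | step 5 | (2R,3E)-5-methylhexa-3,5-dien-2-ol | C[C@@H](O)/C=C/C(C)=C
F3 | step 5 | (2R,3E)-5-methylhexa-3,5-dien-2-yl 2-methyl-3-oxobutanoate | CC(=O)C(C)C(=O)O[C@H](C)/C=C/C(C)=C
F4 | step 5 | (2S,3R,4E)-2-acetyl-2-methyl-3-(prop-1-en-2-yl)hex-4-enoic acid | C/C=C/[C@H](C(C)=C)[C@@](C)(C(C)=O)C(=O)O
F5 | step 5 | benzyl (2S,3R,4E)-2-acetyl-2-methyl-3-(prop-1-en-2-yl)hex-4-enoate | C/C=C/[C@H](C(C)=C)[C@@](C)(C(C)=O)C(=O)OCc1ccccc1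
F6 | step 10 | benzyl (2S,3S)-2-acetyl-3-(2-chloropropan-2-yl)-2-methyl-5-(2-methyl-1,3-dioxolan-2-yl)pentanoate | CC1(OCCO1)CC[C@H](C(C)(C)Cl)[C@@](C)(C(C)=O)C(=O)OCc2ccccc2
F7 | step 10 | benzyl (2S,3S)-3-(2-chloropropan-2-yl)-2-[3-(dimethylamino)propanoyl]-2-methyl-5-(2-methyl-1,3-dioxolan-2-yl)pentanoate | CC1(OCCO1)CC[C@H](C(C)(C)Cl)[C@@](C)(C(=O)CCN(C)C)C(=O)OCc2ccccc2
F8 | step 10 | N-methyl quaternary ammonium iodide of F7 | CC1(OCCO1)CC[C@H](C(C)(C)Cl)[C@@](C)(C(=O)CC[N+](C)(C)C)C(=O)OCc2ccccc2.[I-]
F9 | step 10 | benzyl (2S,3S)-2-acryloyl-3-(2-chloropropan-2-yl)-2-methyl-5-(2-methyl-1,3-dioxolan-2-yl)pentanoate | CC1(OCCO1)CC[C@H](C(C)(C)Cl)[C@@](C)(C(=O)C=C)C(=O)OCc2ccccc2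
F10 | step 15 | (1H-imidazol-1-yl){(1R,2R)-1,3,3-trimethyl-2-[2-(2-methyl-1,3-dioxolan-2-yl)ethyl]cyclohexyl}methanone | CC1(OCCO1)CC[C@@H]2C(C)(C)CCC[C@@]2(C)C(=O)n3ccnc3
F11 | step 15 | 2-(phenylsulfonyl)-1-{(1R,2R)-1,3,3-trimethyl-2-[2-(2-methyl-1,3-dioxolan-2-yl)ethyl]cyclohexyl}ethan-1-one | CC1(OCCO1)CC[C@@H]2C(C)(C)CCC[C@@]2(C)C(=O)CS(=O)(=O)c3ccccc3
F12 | step 15 | (2E)-3-methyl-6-oxo-5-(phenylsulfonyl)-6-{(1R,2R)-1,3,3-trimethyl-2-[2-(2-methyl-1,3-dioxolan-2-yl)ethyl]cyclohexyl}hex-2-en-1-yl acetate (mixture at C5) | CC1(OCCO1)CC[C@@H]2C(C)(C)CCC[C@@]2(C)C(=O)C(C/C(C)=C/COC(C)=O)S(=O)(=O)c3ccccc3
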